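I wanted to know how much target this flask holds at its best, and when.

| flask | solid substrate | reagent | remark | time |
|---|---|---|---|---|
| zeta | 0.070 M | 0.28 M (fed, over 8.0 min) | run made earlier; the fed solution adds 0.10 times the starting volume |  |
| alpha | 0.28 M | 0.28 M (fed, over 8.0 min) | run made earlier; the fed solution adds 0.10 times the starting volume |  |
| epsilon | 0.14 M | 0.42 M (fed, over 8.0 min) | run made earlier; the fed solution adds 0.10 times the starting volume |  |
| flask | 0.14 M | 0.280 M (fed, over 8.0 min) | the fed solution adds 0.10 times the starting volume | 8.0 h |

| run | time / h | target / % |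
|---|---|---|
| zeta | 0.100 | 7.5 |
| zeta | 0.200 | 17.6 |
| zeta | 0.333 | 14.2 |
| zeta | 0.667 | 5.1 |
| zeta | 1.33 | 3.5 |
| zeta | 2.50 | 4.1 |
| zeta | 5.00 | 3.4 |
| alpha | 0.100 | 1.9 |
| alpha | 0.200 | 4.1 |
| alpha | 0.333 | 4.8 |
| alpha | 0.667 | 4.8 |
| alpha | 1.33 | 3.7 |
| alpha | 2.50 | 4.0 |
| alpha | 5.00 | 3.2 |
| epsilon | 0.100 | 5.7 |
| epsilon | 0.250 | 12.3 |
| epsilon | 0.667 | 7.5 |
| epsilon | 2.00 | 4.1 |
| epsilon | 5.00 | 4.1 |

(standard deviation of a reading: 0.3 percentage points)

- time, not beyond 8.0 h, at which the flask holds most target
- the amount of target, in percent of the solid substrate charged, at that time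

- charges are per starting volume, the dose included; the dosed solution carries all of it
- given per volume of solution although it is solid: solid substrate
- the earlier runs were read with a standard deviation of 0.3 percentage points
- at the start none of the solid substrate is in solution

One thing looked wrong at first: the zeta run peaked at 17.6 % of its solid and the alpha run at 4.8 %, yet at 5.00 h they read 3.4 % and 3.2 %. So the late level followed the solid charged, and the peak did not. In molarity the peaks read 0.0123 M and 0.0134 M, close although alpha had 4.00 times the solid. Epsilon, with 1.50 times alpha's reagent and half its solid, read 1.50 times alpha's target in molarity at 0.100 h. I therefore called target at the top, over reagent charged, the ceiling share, and alpha's flat top gave 4.80 %.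

For the flask this gave me 9.60 % of its solid. Zeta's highest reading came at 0.200 h, so scaling that time with the solid put the flask at 0.400 h. The same scaling put alpha at 0.800 h, later than its last high reading at 0.667 h, so I held this time as rough.

The forecast said 9 % (8 % to 10.2 %) at 0.25 h (0.17 h to 0.36 h), noting that “The fall comes sooner with less solid”. Its time stood earlier than mine.

The flask gave 9.83 % at 0.405 h.

    starting material + reagent ⇌ target (K = 3.40 M⁻¹, k = 0.0120 M⁻¹ s⁻¹)
    target ⇌ isomer of the product (K = 25.0, k = 0.00410 s⁻¹)
    solid substrate ⇌ starting material, rate k3*(cs3 - [starting material]) while solid is left; crystals form when [starting material] > cs3 (solubility = 0.0560 M, k = 0.00260 s⁻¹)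

The ceiling share had given 9.60 %, slightly below the flask's result, and at that best time 23.4 % of the solid remained. I used the same share on a neighbour like this flask but with a quarter of the reagent, 0.070 M, which made reagent the limiting reagent by charge at 0.500 equiv. It gave 2.40 %, and that flask reached 3.07 %, more than reckoned. At 8.00 h starting material in that neighbour held 44.0 % of the solid charged.

The earlier runs and the new flask stem from a simulated flask from invented constants; noise was put on by code.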